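Numbering: ring A = C1 (angelate carbinol), C2, C3 (CH3), C4 (OAc), C5, C6; side chain C7 (CH3)–C8–C9 (OAc)–C10=C11(CH3)2.
Cuts: the three ester C–O bonds, then C9–C10, C7=C8 and C7–CH3 in the chain, then C2–C3, C4–C5 and C6=C1 in ring A.
Enabling feature: ring A is three two-carbon pieces, C1–C2 (acetaldehyde), C3–C4 (nitropropene) and C5–C6 carrying C7 (acrolein). C4 lies 1,4 to C1 and needs acyl-anion polarity, which NO2 supplies before it becomes the C4 oxygen.
Forward: ring A closes first, in one flask (step 3). Ring B, a δ-lactone O–C9–C8–C7–C6–C1, is then closed onto it as a rigid template and reopened when C10–C11 is added. The esters come last.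
Stereochemistry: C3 comes from the amine catalyst. A ligand-set C7 carbinol steers the epoxide oxygen onto C1 and is then erased. C6 is set by equilibration in a chair locked by equatorial CH3 and NO2, C7 by axial hydride delivery in ring B, C4 by LiBH(s-Bu)3, and C9 by oxazaborolidine reduction.

Key step: step 3

Assumption: the facial sense of the chiral amine (step 3), the amino alcohol ligand (step 4) and the oxazaborolidine (step 17) is taken from their behaviour with simpler aldehydes, nitroalkenes and enones; all three are available in both mirror-image forms.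

Step 1
Reactants: 1 acetaldehyde; 2 nitromethane
Product: 3 1-nitropropan-2-ol (racemic)
Conditions: KOH (cat.), MeOH, 0 °C to rt, 2 in excess
Reagents that add atoms: none
Why: Henry (nitroaldol) addition of the nitromethane anion to the aldehyde; the racemic carbinol centre disappears in step 2.

Step 2
Reactants: 3 1-nitropropan-2-ol
Product: 4 (E)-1-nitroprop-1-ene
Conditions: (CF3CO)2O, Et3N, CH2Cl2, −10 °C
Reagents that add atoms: none
Why: O-trifluoroacetylation followed by E1cB elimination through the nitronate, the standard dehydration of β-nitro alcohols, which should give the more stable E alkene.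

Step 3
Reactants: 1 acetaldehyde; 4 (E)-1-nitroprop-1-ene; 5 acrolein
Product: 8 (4S,5S)-4-methyl-5-nitrocyclohex-1-ene-1-carbaldehyde, via (S)-3-methyl-4-nitrobutanal 6 (not isolated), via (3S)-3-methyl-4-nitroheptanedial 7 (not isolated)
Conditions: (R)-2-[diphenyl(trimethylsilyloxy)methyl]pyrrolidine (20 mol %), 1 (5 equiv), 1,4-dioxane, 10 °C to rt; excess 1 evaporated; then 5 (1.2 equiv), PhCO2H (20 mol %), toluene, 0 °C to rt
Reagents that add atoms: none
Why: The amine turns 1 into an enamine that adds to C3 of 4 (first Michael step, C2–C3) and hydrolysis releases 6; the nitronate of 6 adds to the iminium ion of 5 (second Michael step, C4–C5), and the enamine left at C6–C7 attacks the C1 aldehyde and loses water (C6=C1). The closest known reaction type is the amine-catalysed aldehyde/nitroalkene/enal Michael–Michael–aldol-condensation triple cascade. The one ring closes in the 6-(enolexo)-exo-trig mode. C3 is fixed by the diphenyl(silyloxy)methyl group, which shields one face of the anti enamine, and the (R)-catalyst is chosen because the (S)-catalyst builds the mirror-image arrangement at the β-carbon of nitroalkenes; C4 is set by nitronate equilibration, which places NO2 equatorial and trans to CH3. Role selectivity is needed because 1 could also add to 5 or to itself: 4 is by far the best acceptor for the enamine, 1 is stripped off (b.p. 20 °C) before 5 enters, and 5 has no enolisable position. Regioselectivity of the aldol step follows from the catalyst remaining bound as the C6 enamine after the second Michael step, so that C6 rather than C2 is the nucleophile.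

Step 4
Reactants: 8 (4S,5S)-4-methyl-5-nitrocyclohex-1-ene-1-carbaldehyde
Product: 9 (1R)-1-[(4S,5S)-4-methyl-5-nitrocyclohex-1-en-1-yl]ethan-1-ol
Conditions: Me2Zn (3 equiv), (+)-MIB [(2R)-3-exo-morpholinoisoborneol] (5 mol %), toluene, 0 °C to rt; aq NH4Cl
Reagents that add atoms: dimethylzinc, C[Zn]C
Why: Amino-alcohol-catalysed asymmetric 1,2-addition of a dialkylzinc to an aldehyde, in which the (+)-ligand (antipode of the one that gives S carbinols) should deliver CH3 to give the (7R)-carbinol while the weakly basic reagent spares the nitro group.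

Step 5
Reactants: 9 (1R)-1-[(4S,5S)-4-methyl-5-nitrocyclohex-1-en-1-yl]ethan-1-ol
Product: 10 (1R)-1-[(1R,3S,4S,6R)-4-methyl-3-nitro-7-oxabicyclo[4.1.0]heptan-1-yl]ethan-1-ol (epoxide on the ring face that carries the C3 methyl)
Conditions: VO(acac)2 (2 mol %), t-BuOOH, CH2Cl2, 0 °C
Reagents that add atoms: tert-butyl hydroperoxide, CC(C)(C)OO
Why: Hydroxyl-directed vanadium-catalysed epoxidation of an allylic alcohol, where C5H2 geminal and only H cis to the carbinol carbon make A(1,2) strain select the rotamer in which the (7R)-alkoxide holds the peroxide over the face of the C3 methyl, setting the C1–O bond on that face.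

Step 6
Reactants: 10 epoxy alcohol
Product: 11 1-[(1S,3S,4S,6R)-4-methyl-3-nitro-7-oxabicyclo[4.1.0]heptan-1-yl]ethan-1-one
Conditions: Dess–Martin periodinane, pyridine, CH2Cl2, 0 °C to rt
Reagents that add atoms: none
Why: Dess–Martin oxidation of a secondary alcohol under near-neutral conditions that spare the epoxide and the nitro group; the relay centre C7 is erased once it has served.

Step 7
Reactants: 11 epoxy ketone
Product: 12 1-[(1R,2R,4S,5S)-2-hydroxy-4-methyl-5-nitrocyclohexyl]ethan-1-one
Conditions: PhSeSePh, NaBH4, EtOH, 0 °C; then 11, AcOH (cat.), 0 °C to rt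
Reagents that add atoms: none
Why: Reductive Cα–O cleavage of an α,β-epoxy ketone with sodium phenylseleno(triethoxy)borate leaves the C1–O bond untouched, and C6 is protonated and equilibrated through the enol to the equatorial acetyl group because equatorial CH3, NO2 and OH hold the chair.

Step 8
Reactants: 12 β-hydroxy ketone; 13 2-(diethoxyphosphoryl)acetic acid
Product: 14 (1R,2R,4S,5S)-2-acetyl-5-methyl-4-nitrocyclohexyl 2-(diethoxyphosphoryl)acetate
Conditions: DCC, DMAP (5 mol %), CH2Cl2, 0 °C
Reagents that add atoms: none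
Why: Steglich esterification of the equatorial C1 alcohol at low temperature, mild enough that the aldol should not dehydrate.

Step 9
Reactants: 14 phosphonoacetate
Product: 15 (4aS,6S,7S,8aR)-4,7-dimethyl-6-nitro-4a,5,6,7,8,8a-hexahydro-2H-chromen-2-one
Conditions: LiCl, i-Pr2NEt, MeCN, rt, high dilution
Reagents that add atoms: none
Why: Intramolecular Horner–Wadsworth–Emmons olefination under Masamune–Roush conditions, in which the amine removes only the lithium-chelated phosphonate proton so that ring B (C7=C8, trans-fused through the diequatorial C1–O and C6–C7 bonds) should close before the β-acyloxy ketone eliminates.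

Step 10
Reactants: 15 unsaturated lactone
Product: 16 (4R,4aS,6S,7S,8aR)-4,7-dimethyl-6-nitrooctahydro-2H-chromen-2-one
Conditions: Cu(OAc)2 (5 mol %), 1,2-(Ph2P)2C6H4 (5 mol %), (EtO)2MeSiH, t-BuOH, toluene, rt
Reagents that add atoms: none
Why: Copper hydride conjugate reduction of a β,β-disubstituted unsaturated lactone, where the rigid trans-fused bicycle should take hydride at C7 axially and anti to H6, leaving the C7 methyl equatorial (7R); nitroalkanes are known to tolerate these conditions.

Step 11
Reactants: 16 nitro lactone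
Product: 18 (4R,4aS,7S,8aR)-4,7-dimethylhexahydro-2H-chromene-2,6(3H)-dione, via potassium nitronate 17 (not isolated)
Conditions: t-BuOK (1.05 equiv), THF, 0 °C; then dimethyldioxirane, acetone, 0 °C
Reagents that add atoms: dimethyldioxirane, CC1(C)OO1
Why: Oxidative Nef reaction in which the most acidic C–H (C4) is removed and the dioxirane cleaves the C=N bond of 17 to the ketone; C3 becomes enolisable but is safe because its equatorial methyl is already the stable arrangement in the trans-fused bicycle.

Step 12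
Reactants: 18 keto lactone
Product: 19 (4R,4aS,6R,7S,8aR)-6-hydroxy-4,7-dimethyloctahydro-2H-chromen-2-one
Conditions: LiBH(s-Bu)3 (1.1 equiv), THF, −78 °C; then H2O2, pH 7 buffer
Reagents that add atoms: none
Why: Diastereoselective ketone reduction with a bulky trialkylborohydride, which attacks along the equatorial trajectory (as with 2-methylcyclohexanone) to give the axial C4 alcohol cis to the C3 methyl, while the lactone is inert at −78 °C.

Step 13
Reactants: 19 hydroxy lactone
Product: 20 (4R,4aS,6R,7S,8aR)-6-(tert-butyldimethylsilyloxy)-4,7-dimethyloctahydro-2H-chromen-2-one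
Conditions: TBSOTf, 2,6-lutidine, CH2Cl2, 0 °C
Reagents that add atoms: tert-butyldimethylsilyl trifluoromethanesulfonate, CC(C)(C)[Si](C)(C)OS(=O)(=O)C(F)(F)F
Why: Silyl ether formation with the triflate, reactive enough for the hindered axial alcohol, masks C4–OH against the organolithium of step 14.

Step 14
Reactants: 20 silyl lactone; 21 1-bromo-2-methylprop-1-ene
Product: 23 (6R)-6-[(1S,2R,4S,5R)-5-(tert-butyldimethylsilyloxy)-2-hydroxy-4-methylcyclohexyl]-2-methylhept-2-en-4-one, via 2-methylprop-1-enyllithium 22 (not isolated)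
Conditions: 21, t-BuLi (2 equiv), Et2O, −78 °C; then 20, THF, −78 °C; aq NH4Cl
Reagents that add atoms: none
Why: Halogen–lithium exchange followed by single addition of an alkenyllithium to a lactone (C9–C10), in which the tetrahedral lithium alkoxide persists at −78 °C and collapses only on work-up to the conjugated hydroxy enone, freeing C1–OH.

Step 15
Reactants: 23 hydroxy enone; 24 angelic acid [(Z)-2-methylbut-2-enoic acid]
Product: 26 (1R,2S,4R,5S)-4-(tert-butyldimethylsilyloxy)-5-methyl-2-[(2R)-6-methyl-4-oxohept-5-en-2-yl]cyclohexyl (Z)-2-methylbut-2-enoate, via angelic 2,4,6-trichlorobenzoic anhydride 25 (not isolated)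
Conditions: 24, 2,4,6-Cl3C6H2COCl, Et3N, toluene, rt; then 23, 80 °C
Reagents that add atoms: none
Why: Yamaguchi-type mixed-anhydride acylation without a nucleophilic catalyst, the established way to angeloylate hindered alcohols without Z-to-E isomerisation, which should acylate the secondary C1–OH of the open hydroxy ketone rather than any tertiary hemiketal hydroxyl.

Step 16
Reactants: 26 silyl angelate
Product: 27 (1R,2S,4R,5S)-4-hydroxy-5-methyl-2-[(2R)-6-methyl-4-oxohept-5-en-2-yl]cyclohexyl (Z)-2-methylbut-2-enoate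
Conditions: HF·pyridine, pyridine, THF, 0 °C to rt
Reagents that add atoms: none
Why: Buffered fluoride cleavage of the silyl ether, placed before the ketone reduction so that the ionisable C9 allylic alcohol never meets HF; the enone and the angelate are inert.

Step 17
Reactants: 27 hydroxy enone angelate
Product: 28 (1R,2S,4R,5S)-4-hydroxy-2-[(2R,4R)-4-hydroxy-6-methylhept-5-en-2-yl]-5-methylcyclohexyl (Z)-2-methylbut-2-enoate
Conditions: (S)-2-methyl-CBS-oxazaborolidine (20 mol %), catecholborane, toluene, −78 °C; aq NaHCO3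
Reagents that add atoms: none
Why: Corey–Bakshi–Shibata reduction in which the alkenyl group acts as the large and C8H2 as the small substituent, so the (S)-catalyst should give the (9R)-allylic alcohol by 1,2-reduction only, and catecholborane at −78 °C leaves the ester and the alkenes alone.

Step 18
Reactants: 28 diol
Product: 29 (1R,2S,4R,5S)-4-acetoxy-2-[(2R,4R)-4-acetoxy-6-methylhept-5-en-2-yl]-5-methylcyclohexyl (Z)-2-methylbut-2-enoate (target)
Conditions: Ac2O, pyridine, DMAP (cat.), CH2Cl2, 0 °C to rt
Reagents that add atoms: acetic anhydride, CC(=O)OC(C)=O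
Why: Double O-acetylation of C4–OH and C9–OH with retention at both centres; a formed angelate ester does not isomerise under these conditions.

Compound list
1 | acetaldehyde | CC=O | starting material
2 | nitromethane | C[N+](=O)[O-] | starting material
3 | 1-nitropropan-2-ol (racemic) | CC(O)C[N+](=O)[O-] | intermediate
4 | (E)-1-nitroprop-1-ene | C/C=C/[N+](=O)[O-] | intermediate
5 | acrolein | C=CC=O | starting material
6 | (S)-3-methyl-4-nitrobutanal | O=CC[C@H](C)C[N+](=O)[O-] | intermediate
7 | (3S)-3-methyl-4-nitroheptanedial (C4 labile) | O=CC[C@H](C)C([N+](=O)[O-])CCC=O | intermediate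
8 | (4S,5S)-4-methyl-5-nitrocyclohex-1-ene-1-carbaldehyde | O=CC1=CC[C@H](C)[C@@H]([N+](=O)[O-])C1 | intermediate
9 | (1R)-1-[(4S,5S)-4-methyl-5-nitrocyclohex-1-en-1-yl]ethan-1-ol | C[C@@H](O)C1=CC[C@H](C)[C@@H]([N+](=O)[O-])C1 | intermediate
10 | (1R)-1-[(1R,3S,4S,6R)-4-methyl-3-nitro-7-oxabicyclo[4.1.0]heptan-1-yl]ethan-1-ol | O1[C@@H]2C[C@H](C)[C@@H]([N+](=O)[O-])C[C@]12[C@@H](C)O | intermediate
11 | 1-[(1S,3S,4S,6R)-4-methyl-3-nitro-7-oxabicyclo[4.1.0]heptan-1-yl]ethan-1-one | O1[C@@H]2C[C@H](C)[C@@H]([N+](=O)[O-])C[C@]12C(C)=O | intermediate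
12 | 1-[(1R,2R,4S,5S)-2-hydroxy-4-methyl-5-nitrocyclohexyl]ethan-1-one | O[C@@H]1C[C@H](C)[C@@H]([N+](=O)[O-])C[C@H]1C(C)=O | intermediate
13 | 2-(diethoxyphosphoryl)acetic acid | CCOP(=O)(CC(=O)O)OCC | starting material
14 | (1R,2R,4S,5S)-2-acetyl-5-methyl-4-nitrocyclohexyl 2-(diethoxyphosphoryl)acetate | CCOP(=O)(OCC)CC(=O)O[C@@H]1C[C@H](C)[C@@H]([N+](=O)[O-])C[C@H]1C(C)=O | intermediate
15 | (4aS,6S,7S,8aR)-4,7-dimethyl-6-nitro-4a,5,6,7,8,8a-hexahydro-2H-chromen-2-one | O=C1O[C@@H]2C[C@H](C)[C@@H]([N+](=O)[O-])C[C@H]2C(C)=C1 | intermediate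
16 | (4R,4aS,6S,7S,8aR)-4,7-dimethyl-6-nitrooctahydro-2H-chromen-2-one | O=C1O[C@@H]2C[C@H](C)[C@@H]([N+](=O)[O-])C[C@H]2[C@H](C)C1 | intermediate
17 | potassium nitronate of 16 | [K+].O=C1O[C@@H]2C[C@H](C)C(=[N+]([O-])[O-])C[C@H]2[C@H](C)C1 | intermediate
18 | (4R,4aS,7S,8aR)-4,7-dimethylhexahydro-2H-chromene-2,6(3H)-dione | O=C1O[C@@H]2C[C@H](C)C(=O)C[C@H]2[C@H](C)C1 | intermediate
19 | (4R,4aS,6R,7S,8aR)-6-hydroxy-4,7-dimethyloctahydro-2H-chromen-2-one | O=C1O[C@@H]2C[C@H](C)[C@H](O)C[C@H]2[C@H](C)C1 | intermediate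
20 | (4R,4aS,6R,7S,8aR)-6-(tert-butyldimethylsilyloxy)-4,7-dimethyloctahydro-2H-chromen-2-one | O=C1O[C@@H]2C[C@H](C)[C@H](O[Si](C)(C)C(C)(C)C)C[C@H]2[C@H](C)C1 | intermediate
21 | 1-bromo-2-methylprop-1-ene | CC(C)=CBr | starting material
22 | 2-methylprop-1-enyllithium | [Li]C=C(C)C | intermediate
23 | (6R)-6-[(1S,2R,4S,5R)-5-(tert-butyldimethylsilyloxy)-2-hydroxy-4-methylcyclohexyl]-2-methylhept-2-en-4-one | O[C@@H]1C[C@H](C)[C@H](O[Si](C)(C)C(C)(C)C)C[C@H]1[C@H](C)CC(=O)C=C(C)C | intermediate
24 | angelic acid, (Z)-2-methylbut-2-enoic acid | C/C=C(/C)C(=O)O | starting material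
25 | angelic 2,4,6-trichlorobenzoic anhydride | C/C=C(/C)C(=O)OC(=O)c1c(Cl)cc(Cl)cc1Cl | intermediate
26 | (1R,2S,4R,5S)-4-(tert-butyldimethylsilyloxy)-5-methyl-2-[(2R)-6-methyl-4-oxohept-5-en-2-yl]cyclohexyl (Z)-2-methylbut-2-enoate | C/C=C(/C)C(=O)O[C@@H]1C[C@H](C)[C@H](O[Si](C)(C)C(C)(C)C)C[C@H]1[C@H](C)CC(=O)C=C(C)C | intermediate
27 | (1R,2S,4R,5S)-4-hydroxy-5-methyl-2-[(2R)-6-methyl-4-oxohept-5-en-2-yl]cyclohexyl (Z)-2-methylbut-2-enoate | C/C=C(/C)C(=O)O[C@@H]1C[C@H](C)[C@H](O)C[C@H]1[C@H](C)CC(=O)C=C(C)C | intermediate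
28 | (1R,2S,4R,5S)-4-hydroxy-2-[(2R,4R)-4-hydroxy-6-methylhept-5-en-2-yl]-5-methylcyclohexyl (Z)-2-methylbut-2-enoate | C/C=C(/C)C(=O)O[C@@H]1C[C@H](C)[C@H](O)C[C@H]1[C@H](C)C[C@H](C=C(C)C)O | intermediate
29 | (1R,2S,4R,5S)-4-acetoxy-2-[(2R,4R)-4-acetoxy-6-methylhept-5-en-2-yl]-5-methylcyclohexyl (Z)-2-methylbut-2-enoate (CNP0286954.1) | C/C=C(/C)C(=O)O[C@@H]1C[C@H](C)[C@H](OC(C)=O)C[C@H]1[C@H](C)C[C@H](C=C(C)C)OC(C)=O | target

Total step count: 18. Longest linear sequence: 18 steps (1 and 2 to 29); compounds 5, 13, 21 and 24 are bought.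

Steps most likely to fail

Step 3. Oligomerisation of acrolein, self-aldolisation of acetaldehyde and a second conjugate addition of the nitronate to acrolein may outrun the three-component sequence. The fallback sets out from 4 and returns at 8, forming the same three bonds one at a time with the C1 carbonyl masked.
- The amine-catalysed addition of 1 to 4 is stopped at 6, which is isolated. HC(OMe)3 and catalytic TsOH convert it into (2S)-4,4-dimethoxy-2-methyl-1-nitrobutane F1.
- Base-catalysed conjugate addition of F1 to 5 (Et3N, MeCN) gives (5S)-7,7-dimethoxy-5-methyl-4-nitroheptanal F2.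
- TMSOTf and i-Pr2NEt turn the free aldehyde into its silyl enol ether and ionise the acetal. An intramolecular Mukaiyama aldol-type addition, with C6 necessarily the nucleophile and C1 the electrophile, then closes the ring to (4S)-2-methoxy-4-methyl-5-nitrocyclohexane-1-carbaldehyde F3.
- DBU eliminates methanol and equilibrates C4, giving 8.

Step 9. β-Elimination of the acyloxy group through the C6 enolate may compete with a slow olefination of the hindered methyl ketone. The fallback sets out from 12 and returns at 15, replacing the olefination by an aldol-type C7–C8 bond formation with a weakly basic zinc enolate.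
- Bromoacetyl bromide and pyridine give (1R,2R,4S,5S)-2-acetyl-5-methyl-4-nitrocyclohexyl 2-bromoacetate F4.
- RhCl(PPh3)3 (cat.) and Et2Zn in THF at 0 °C trigger an intramolecular Reformatsky reaction to (4aR,6S,7S,8aR)-4-hydroxy-4,7-dimethyl-6-nitrooctahydro-2H-chromen-2-one F5. Its carbinol configuration is immaterial.
- SOCl2 in pyridine dehydrates F5 towards the carbonyl group to give 15.

Step 10. Hydride delivery from the equatorial side (poor facial selectivity at C7) or sluggish addition to the hindered β,β-disubstituted acceptor may occur. The fallback sets out from 15 and returns at 16, with C7 set by hydroxyl direction instead of ring-template control.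
- i-Bu2AlH opens the lactone to (1R,2S,4S,5S)-2-[(2Z)-4-hydroxybut-2-en-2-yl]-5-methyl-4-nitrocyclohexan-1-ol F6.
- In F6, A(1,3) strain places H6 in the alkene plane and C1–OH over one face. Hydrogenation with [Ir(cod)(PCy3)(py)]PF6 in CH2Cl2 should therefore add hydrogen from the C1 side, giving (1R,2S,4S,5S)-2-[(2R)-4-hydroxybutan-2-yl]-5-methyl-4-nitrocyclohexan-1-ol F7.
- TEMPO and PhI(OAc)2 oxidise the primary alcohol through the lactol to 16.

Further compounds
F1 | step 3 | (2S)-4,4-dimethoxy-2-methyl-1-nitrobutane | COC(OC)C[C@H](C)C[N+](=O)[O-]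
F2 | step 3 | (5S)-7,7-dimethoxy-5-methyl-4-nitroheptanal | O=CCCC([N+](=O)[O-])[C@@H](C)CC(OC)OC
F3 | step 3 | (4S)-2-methoxy-4-methyl-5-nitrocyclohexane-1-carbaldehyde | O=CC1CC([N+](=O)[O-])[C@@H](C)CC1OC
F4 | step 9 | (1R,2R,4S,5S)-2-acetyl-5-methyl-4-nitrocyclohexyl 2-bromoacetate | O=C(CBr)O[C@@H]1C[C@H](C)[C@@H]([N+](=O)[O-])C[C@H]1C(C)=O
F5 | step 9 | (4aR,6S,7S,8aR)-4-hydroxy-4,7-dimethyl-6-nitrooctahydro-2H-chromen-2-one | O=C1O[C@@H]2C[C@H](C)[C@@H]([N+](=O)[O-])C[C@H]2C(C)(O)C1
F6 | step 10 | (1R,2S,4S,5S)-2-[(2Z)-4-hydroxybut-2-en-2-yl]-5-methyl-4-nitrocyclohexan-1-ol | O[C@@H]1C[C@H](C)[C@@H]([N+](=O)[O-])C[C@H]1/C(C)=C\CO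
F7 | step 10 | (1R,2S,4S,5S)-2-[(2R)-4-hydroxybutan-2-yl]-5-methyl-4-nitrocyclohexan-1-ol | O[C@@H]1C[C@H](C)[C@@H]([N+](=O)[O-])C[C@H]1[C@H](C)CCO
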